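No rate constant of this flask is given, so the constants have to be read off two earlier runs made at other charges.

| flask | substrate | remark | time |
|---|---|---|---|
| south-west | 10 mM | run made earlier |  |
| north-west | 15 mM | run made earlier |  |
| elm | 20 mM |  | 3.0 min |
| ash | 20 mM |  | 8.0 min |
| birch | 20 mM |  | 20 min |

- south-west (time / min: target / %, substrate / %): 0.200: 0.4, 71.1; 0.333: 2.1, 60.5; 0.667: 5.7, 46.0; 1.33: 12.6, 33.5; 2.50: 20.7, 20.4
- north-west (time / min: target / %, substrate / %): 0.200: 1.0, 71.4; 0.667: 5.9, 46.0; 1.00: 9.1, 38.9; 1.50: 13.6, 30.6; 2.50: 20.7, 20.5

(each reading ± 0.3 percentage points)

- the numbers in the tables scatter by 0.3 percentage points (one standard deviation)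
- a reading or a percentage of target counts all its forms, free or not
- a reading of substrate is of its free form alone

* which of the two there is more of at the end, elm (side product / target)
* which of the two there is more of at the end, ash (side product / target)
* which of the two there is more of at the end, birch (side product / target)
* amount of target at the end, in percent of the substrate charged, elm
* amount of target at the end, in percent of the substrate charged, ash
* amount of target at the end, in percent of the substrate charged, birch

At the last reading, 2.50 min, the two runs show target 20.7% and 20.7%, and substrate 20.4% and 20.5%. At that reading the percentages do not follow the charge, so the runs can be read as first order and carried over to 20 mM.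

It pays to work with what is left, not with what is made. Substrate drops fast and then falls in a slow tail, with a rate constant of about 0.412 min⁻¹ over the last two readings of each run. My rule is that in this tail the target still to come shrinks by the same fraction as substrate. Solving that for the last two readings gives 33.3% in the south-west run and 35.1% in the north-west run. Their mean, 34.2%, is the target ceiling: the share of the charge that ever becomes target, its overall selectivity. Letting the gap to this ceiling shrink from 2.50 min on, I reckon target at 23.2% in elm, 32.8% in ash and 34.2% in birch.

Side product was never read, and here two chemists part. At 2.50 min the south-west run leaves 58.9% unseen. The first chemist calls most of that finished side product, about 35 against about 24 in a hidden form. The second calls it waiting stock: at 0.200 min target is 0.4% with 28.5% already unseen, so target visibly lags, and side product may lag as well. The second, with whom I side, expects target ahead in elm and ash, and side product ahead in birch; by my ceiling, the share of side product is bound in the end for 65.8%.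

The forecast is the first chemist's: “side product dominates throughout”, so side product leads in all three flasks, with target at 24%, 35% and 36.5%, on a ceiling of about 38, where mine stands at 34.2%.

The flasks give target 23.0% against side product 6.27% in elm, 32.5% against 27.2% in ash, and 34.0% against 55.1% in birch.

    intermediate B → target (k = 0.00646 s⁻¹)
    substrate → intermediate A (k = 0.00734 s⁻¹)
    substrate + target ⇌ idle adduct, settled at all times (K = 18.2 M⁻¹)
    intermediate A → intermediate C (k = 0.0263 s⁻¹)
    intermediate C → side product (k = 0.00181 s⁻¹)
    substrate ⇌ intermediate B (K = 0.680, k = 0.0272 s⁻¹)

The first chemist's view belongs to late times, as in birch, and to elm left until 12 min, where the time alone is changed. The same reckoning puts target there at 33.9%. The flask gives 33.7% of target and 40.3% of side product, which is now ahead. Against the 65.8% bound for side product, 25.5% is still to arrive, and intermediate C holds 25.0%.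

Readings and results are calculated for an exercise; the scatter is artificial.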